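The route rests on cutting C4–C5, the unfunctionalised CH2–CH2 bond of the eleven-membered carbocycle, together with C6–C13 and O14–C15 (numbering below). In one operation a primary C4 radical closes a 15-membered ring on the diene terminus C5. The adduct radical is reduced to a dienolate, C6 adds transannularly to the C13 ketone (cyclohexene ring C6–C8/C10/C12/C13), and the alkoxide lactonises onto C15. The step exploits that C5 is the δ-position of the ring's C9 enoate and that spiro C13 is a lactone carbinol. The precursor is monocyclic: ring C16/C18–C22 as a cyclohexene bearing an iodoalkyl and a keto-dienoate arm. Its stereocentres are relayed from one catalytic Diels–Alder reaction.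

Key step: step 20

Remarks on the chemistry
* Numbering: the skeleton atoms of the target SMILES are counted from left to right and the five exocyclic oxygens are left out. This gives C1 (CH3 on C2), C9 (CO2H), C11 (CH3 on C10), O14 (lactone O), C15 (lactone C=O), C17 (CH3 on C16), C18/C19 (diketone) and C24 (CH3 on C23).
* Faces of ring C16/C18–C22: β is the face that carries C13, C15 and C23 in the target, α is the face of the C17 methyl.
* Assumption: the target is delivered as the 1,2-diketone tautomer that is drawn. Enolisation towards the bridgehead C20 is taken to be disfavoured.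
* Assumption: the sense of induction in step 6 follows the accepted formyl C–H···O model for cationic oxazaborolidines. The mirror-image catalyst is equally available.
* Commercial starting materials: 1, 4, 8, 9, 25, 28.

Step 1
Reactants: 1 (S)-citronellol
Product: 2 (S)-citronellyl chloride
Conditions: PPh3, NCS, CH2Cl2, 0 °C → rt
Reagents that add atoms: N-chlorosuccinimide O=C1CCC(=O)N1Cl
Why: Appel-type chlorination replaces the primary hydroxyl at C4 by SN2 and leaves the trisubstituted alkene and the bought C2 stereocentre untouched.

Step 2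
Reactants: 2 (S)-citronellyl chloride
Product: 3 (4S)-6-chloro-4-methylhexanoic acid
Conditions: RuCl3 (2 mol %), NaIO4, CCl4–MeCN–H2O, rt
Reagents that add atoms: sodium periodate [Na+].[O-]I(=O)(=O)=O; water O
Why: RuO4-catalysed oxidative cleavage of the only alkene gives the C24 carboxyl and acetone without touching C2 or the alkyl chloride.

Step 3
Reactants: 3 (4S)-6-chloro-4-methylhexanoic acid; 4 (E)-crotonaldehyde
Product: 7 (1E)-buta-1,3-dien-1-yl (4S)-6-chloro-4-methylhexanoate, via acid chloride 5 (not isolated), via potassium dienolate 6 (not isolated)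
Conditions: 3, (COCl)2, DMF (cat.), CH2Cl2; separately 4, KOt-Bu, THF, −78 °C; combine at −78 °C
Reagents that add atoms: none
Why: γ-Deprotonation of crotonaldehyde and O-acylation of the extended enolate (the known route to 1-acyloxybutadienes) give mainly the E dienyl ester, and the minor Z isomer cannot adopt the s-cis form and stays out of step 6.

Step 4
Reactants: 8 tert-butyl diethylphosphonoacetate; 9 1,1-dimethoxypropan-2-one
Product: 10 tert-butyl (2E)-4,4-dimethoxy-3-methylbut-2-enoate
Conditions: NaH, THF, 0 °C → rt
Reagents that add atoms: none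
Why: Horner–Wadsworth–Emmons olefination of the activated methyl ketone gives mainly the E enoate, and any Z isomer converges in step 5.

Step 5
Reactants: 10 tert-butyl (2E)-4,4-dimethoxy-3-methylbut-2-enoate
Product: 11 tert-butyl (2E)-3-methyl-4-oxobut-2-enoate
Conditions: aq. oxalic acid, THF, rt
Reagents that add atoms: water O
Why: Mild acetal hydrolysis frees the enal, spares the tert-butyl ester and equilibrates the alkene to the more stable E isomer.

Step 6
Reactants: 7 (1E)-buta-1,3-dien-1-yl (4S)-6-chloro-4-methylhexanoate; 11 tert-butyl (2E)-3-methyl-4-oxobut-2-enoate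
Product: 12 tert-butyl (1S,5S,6R)-5-{[(4S)-6-chloro-4-methylhexanoyl]oxy}-6-formyl-6-methylcyclohex-3-ene-1-carboxylate
Conditions: (R)-diphenylprolinol-derived B-(o-tolyl)oxazaborolidine·Tf2NH (20 mol %), CH2Cl2, −78 → −40 °C
Reagents that add atoms: none
Why: This is a catalytic enantioselective Diels–Alder reaction of an α-substituted enal, in which the boron-bound formyl group makes C22 the electrophilic terminus so that the nucleophilic diene terminus C21 bonds to it (ortho adduct), formyl-endo approach puts the C18 oxygen cis to C15, the E dienophile puts C13 trans to C15, and the catalyst shields one enal face and so fixes the absolute configuration at C16, C18 and C22.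

Step 7
Reactants: 12 Diels–Alder aldehyde
Product: 13 (1R,2S,6S)-6-(tert-butoxycarbonyl)-2-{[(4S)-6-chloro-4-methylhexanoyl]oxy}-1-methylcyclohex-3-ene-1-carboxylic acid
Conditions: NaClO2, NaH2PO4, 2-methylbut-2-ene, t-BuOH–H2O, rt
Reagents that add atoms: sodium chlorite [Na+].[O-]Cl=O
Why: Pinnick oxidation turns the non-enolisable C15 aldehyde into the acid under buffered conditions that spare both esters, the alkene and the chloride.

Step 8
Reactants: 13 acyloxy acid
Product: 15 (1S,4S,6S)-6-(tert-butoxycarbonyl)-4-[(1R,3S)-1-carboxy-5-chloro-3-methylpentyl]-1-methylcyclohex-2-ene-1-carboxylic acid, via bis-silyl ketene acetal 14 (not isolated)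
Conditions: LDA (2.3 equiv), THF–DMPU 4:1, −78 °C; TMSCl; → 40 °C; 1 M HCl
Reagents that add atoms: none
Why: In this Ireland–Claisen rearrangement LDA in THF–DMPU gives the (Z)-silyl ketene acetal, the suprafacial [3,3] shift delivers C23 to C20 on the β face vacated by the C18 oxygen, and the boat-like transition state usual for cyclohexenyl esters (a chair would push C24 over the ring against the β C15 carboxyl) with the chain outside sets C23, while the non-enolisable C15 carboxylate only consumes base.

Step 9
Reactants: 15 Claisen diacid
Product: 17 (1S,4S,6S)-6-(tert-butoxycarbonyl)-4-[(2R,4S)-6-chloro-1-hydroxy-4-methylhexan-2-yl]-1-methylcyclohex-2-ene-1-carboxylic acid, via C24 mixed anhydride 16 (not isolated)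
Conditions: i-BuOCOCl (1.0 equiv), N-methylmorpholine, THF, −20 °C; NaBH4, MeOH, −20 → 0 °C
Reagents that add atoms: none
Why: In this mixed-anhydride activation and borohydride reduction the C24 carboxyl reacts much faster than the neopentyl C15 carboxyl on quaternary C16, and any C15 mixed anhydride is attacked by hydride at its carbonate carbonyl and reverts to the acid.

Step 10
Reactants: 17 hydroxy acid
Product: 19 (1S,4R,6S)-6-(tert-butoxycarbonyl)-4-[(2R,4S)-6-chloro-4-methylhexan-2-yl]-1-methylcyclohex-2-ene-1-carboxylic acid, via C24 iodide 18 (not isolated)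
Conditions: I2, PPh3, imidazole, THF, 0 °C → rt; then Zn, AcOH, 50 °C
Reagents that add atoms: none
Why: Appel-type iodination followed in the same flask by zinc–acetic acid reduction of the primary iodide turns C24 into the methyl group, and the unactivated alkyl chloride, the alkene, the tert-butyl ester and C23 are not involved.

Step 11
Reactants: 19 acid tert-butyl ester
Product: 22 cis-fused C13/C15 anhydride, via trans-diacid 20 (not isolated), via trans-fused anhydride 21 (not isolated)
Conditions: TFA, CH2Cl2, rt; evaporate; Ac2O, Et3N, DMAP (cat.), toluene, 80 °C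
Reagents that add atoms: none
Why: Acidolysis of the tert-butyl ester is followed by dehydration, and the strained trans-fused five-membered anhydride is enolised by Et3N at C22 (its only acidic C–H) and equilibrates to the less strained cis-fused anhydride, which inverts C22 under thermodynamic control.

Step 12
Reactants: 22 cis-fused anhydride
Product: 24 methyl (1S,4R,6R)-4-[(2R,4S)-6-chloro-4-methylhexan-2-yl]-6-[(ethylsulfanyl)carbonyl]-1-methylcyclohex-2-ene-1-carboxylate, via sodium carboxylate 23 (not isolated)
Conditions: NaSEt (1.0 equiv), THF, −40 °C; then MeI, DMF, rt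
Reagents that add atoms: sodium ethanethiolate CC[S-].[Na+]; iodomethane CI
Why: The unsymmetrical anhydride is opened at the less hindered C13 carbonyl (C15 is neopentyl) and the carboxylate is then O-methylated by SN2, while one equivalent of thiolate at low temperature spares the alkyl chloride and the C22 configuration.

Step 13
Reactants: 25 (R)-methyl hydrogen 3-methylglutarate
Product: 26 1-tert-butyl 5-methyl (3S)-3-methylpentanedioate
Conditions: isobutene, H2SO4 (cat.), CH2Cl2, rt, sealed
Reagents that add atoms: isobutene CC(C)=C
Why: Acid-catalysed addition of the free acid to isobutene protects the future C9 carboxyl, and the bought C10 stereocentre is not involved.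

Step 14
Reactants: 26 mixed diester
Product: 27 (3S)-5-(tert-butoxy)-3-methyl-5-oxopentanoic acid
Conditions: LiOH (1.05 equiv), THF–H2O, 0 °C; then HCl
Reagents that add atoms: lithium hydroxide [Li+].[OH-]
Why: Saponification removes the unhindered methyl ester selectively, because tert-butyl esters resist hydroxide, and this swaps the roles of the two termini.

Step 15
Reactants: 27 tert-butyl hemiester; 28 acrolein
Product: 29 aldol adduct (C7/C8 diastereomer mixture)
Conditions: LDA (2.2 equiv), THF, −78 °C; 28; HCl quench
Reagents that add atoms: none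
Why: In this aldol addition of the carboxylate/ester-enolate dianion the second equivalent of base removes the more acidic α-ester proton at C8, which adds 1,2 to acrolein, and the new C7/C8 centres are erased in step 16.

Step 16
Reactants: 29 aldol adduct
Product: 31 (3S,4E)-4-(tert-butoxycarbonyl)-3-methylhepta-4,6-dienoic acid, via C7 acetate 30 (not isolated)
Conditions: Ac2O, Et3N, DMAP, CH2Cl2, 0 °C; then DBU, rt; aq. work-up
Reagents that add atoms: none
Why: Acetylation and E1cB elimination give the conjugated dienoate, whose favoured E isomer has the vinyl group trans to the ester and cis to C10, as the later six-ring closure requires.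

Step 17
Reactants: 31 dienoate acid
Product: 32 tert-butyl (2E)-2-[(2R)-1-iodopropan-2-yl]penta-2,4-dienoate
Conditions: PhI(OAc)2, I2, CH2Cl2, visible light, 25–40 °C
Reagents that add atoms: iodine II
Why: In this Hunsdiecker-type decarboxylative iodination via the acyl hypoiodite the primary C12 radical is trapped by iodine faster than it can cyclise onto the diene, and C10 is untouched.

Step 18
Reactants: 32 dienoate iodide; 24 thioester
Product: 34 methyl (1S,4R,6R)-6-[(3S,4E)-4-(tert-butoxycarbonyl)-3-methylhepta-4,6-dienoyl]-4-[(2R,4S)-6-chloro-4-methylhexan-2-yl]-1-methylcyclohex-2-ene-1-carboxylate, via alkylzinc iodide 33 (not isolated)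
Conditions: 32, activated Zn, THF, 35 °C; then 24, PdCl2(PPh3)2 (5 mol %), toluene, rt
Reagents that add atoms: none
Why: Fukuyama coupling (Pd-catalysed acylation of an alkylzinc iodide by a thioester) forms C12–C13 under neutral conditions that tolerate the esters, the diene, the alkyl chloride and the epimerisable C22.

Step 19
Reactants: 34 keto chloride
Product: 35 keto iodide (34 with I in place of Cl at C4)
Conditions: NaI, BHT (cat.), butan-2-one, 75 °C
Reagents that add atoms: sodium iodide [Na+].[I-]
Why: Finkelstein exchange at the primary C4 carbon is driven by precipitation of NaCl and is neutral, so C22 and the dienoate are preserved.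

Step 20
Reactants: 35 keto iodide
Product: 38 tetracyclic spirolactone tert-butyl ester with C18=C19 alkene, via macrocyclic dienolate 36 (not isolated), via tertiary alkoxide 37 (not isolated)
Conditions: 4CzIPN (5 mol %), Et3N (5 equiv), Cs2CO3 (3 equiv), MeCN (1 mM, 35 added over 10 h), blue LED, 25 °C; then 45 °C, 6 h
Reagents that add atoms: none
Why: Proposed new method: Photochemically generated α-aminoalkyl radicals abstract iodine from 35, the primary C4 radical adds to the unsubstituted diene terminus C5 (15-endo-trig macrocyclisation), and the ester-stabilised allyl radical is reduced by the reduced photocatalyst to dienolate 36 (radical–polar crossover). The closest known reaction types are radical macrocyclisations of ω-iodoalkyl acrylates, photoredox Giese additions of alkyl iodides and carbanion-terminated radical–polar crossover cyclisations, whereas their merger with a 1,6-addition and a transannular vinylogous aldol reaction is new. Dienolate 36 can react with C13 only at C6, because attack through C8 would give a cyclobutane, so a 6-(enolendo)-exo-trig aldol closes the cyclohexene and contracts the 15-ring to the 11-ring, and alkoxide 37 closes the γ-lactone by 5-exo-trig acyl substitution at the cis C15 ester, which makes the reversible aldol irreversible. C6 and C13 are set in a chair-like aldol transition state in which A(1,3) strain with the ester enolate holds the C11 methyl on C10 pseudoaxial, the bulky C22 residue is equatorial (O14 axial) and the (E)-C6=C7 geometry puts C5 pseudoequatorial, which gives C5, O14 and C11 cis and C5 trans to C22; the same C13 face is the Felkin–Anh face with respect to C22 (attack anti to quaternary C16), so the two fragments are matched. The step needs cyclisation to outrun hydrogen capture and oligomerisation (high dilution, slow addition, no tin hydride or thiol) and C–C formation to outrun protonation of 36, and any α-protonated β,γ-unsaturated macrocycle is re-enolised by Cs2CO3 and drains into the same lactone.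

Step 21
Reactants: 38 tetracyclic alkene
Product: 39 18α,19α-diol
Conditions: OsO4 (5 mol %), NMO, acetone–t-BuOH–H2O, 40 °C
Reagents that add atoms: N-methylmorpholine N-oxide C[N+]1([O-])CCOCC1; water O
Why: In this Upjohn dihydroxylation OsO4 takes the electron-richer C18=C19 alkene and not the C7=C8 enoate, from the α face opposite C15 and C23, and both new carbinol centres are erased in step 22.

Step 22
Reactants: 39 diol
Product: 40 target tert-butyl ester (C18/C19 diketone)
Conditions: IBX (3 equiv), DMSO, rt
Reagents that add atoms: none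
Why: IBX oxidises the 1,2-diol to the 1,2-diketone without C–C cleavage, and C20 becomes epimerisable but is held, since only the C20/C22 cis arrangement can span the eleven-membered ring.

Step 23
Reactants: 40 target tert-butyl ester
Product: 41 CNP0115928.1
Conditions: TFA–CH2Cl2 1:4, 0 °C → rt
Reagents that add atoms: none
Why: Acidolysis of the tert-butyl ester frees the C9 acid without base, so the non-enolisable β-keto lactone and the diketone are not exposed to retro-Claisen or benzilic pathways.

Compound list
1 | (S)-citronellol | C[C@@H](CCC=C(C)C)CCO | starting material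
2 | (S)-citronellyl chloride, (6S)-8-chloro-2,6-dimethyloct-2-ene | C[C@@H](CCC=C(C)C)CCCl | intermediate
3 | (4S)-6-chloro-4-methylhexanoic acid | C[C@@H](CCC(=O)O)CCCl | intermediate
4 | (E)-crotonaldehyde | C/C=C/C=O | starting material
5 | (4S)-6-chloro-4-methylhexanoyl chloride | C[C@@H](CCC(=O)Cl)CCCl | intermediate
6 | potassium (1E)-buta-1,3-dien-1-olate | C=C/C=C/[O-].[K+] | intermediate
7 | (1E)-buta-1,3-dien-1-yl (4S)-6-chloro-4-methylhexanoate | C[C@@H](CCC(=O)O/C=C/C=C)CCCl | intermediate
8 | tert-butyl diethylphosphonoacetate | CCOP(=O)(OCC)CC(=O)OC(C)(C)C | starting material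
9 | 1,1-dimethoxypropan-2-one | CC(=O)C(OC)OC | starting material
10 | tert-butyl (2E)-4,4-dimethoxy-3-methylbut-2-enoate | COC(OC)/C(C)=C/C(=O)OC(C)(C)C | intermediate
11 | tert-butyl (2E)-3-methyl-4-oxobut-2-enoate | O=C/C(C)=C/C(=O)OC(C)(C)C | intermediate
12 | Diels–Alder adduct; C15 formyl and C18 acyloxy β, C17 methyl and C13 ester α | O=C[C@@]1(C)[C@@H](OC(=O)CC[C@H](C)CCCl)C=CC[C@@H]1C(=O)OC(C)(C)C | intermediate
13 | C15 acid of 12 | OC(=O)[C@@]1(C)[C@@H](OC(=O)CC[C@H](C)CCCl)C=CC[C@@H]1C(=O)OC(C)(C)C | intermediate
14 | trimethylsilyl ester and (Z)-trimethylsilyl ketene acetal of 13 | C[Si](C)(C)OC(=O)[C@@]1(C)[C@@H](O/C(O[Si](C)(C)C)=C/C[C@H](C)CCCl)C=CC[C@@H]1C(=O)OC(C)(C)C | intermediate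
15 | Claisen diacid; C23 on C20 β, C18=C19 alkene, C24 as CO2H | OC(=O)[C@@]1(C)C=C[C@@H]([C@H](C(=O)O)C[C@H](C)CCCl)C[C@@H]1C(=O)OC(C)(C)C | intermediate
16 | C24 isobutyl carbonic mixed anhydride of 15 | OC(=O)[C@@]1(C)C=C[C@@H]([C@H](C(=O)OC(=O)OCC(C)C)C[C@H](C)CCCl)C[C@@H]1C(=O)OC(C)(C)C | intermediate
17 | C24 primary alcohol | OC(=O)[C@@]1(C)C=C[C@@H]([C@H](CO)C[C@H](C)CCCl)C[C@@H]1C(=O)OC(C)(C)C | intermediate
18 | C24 primary iodide | OC(=O)[C@@]1(C)C=C[C@@H]([C@H](CI)C[C@H](C)CCCl)C[C@@H]1C(=O)OC(C)(C)C | intermediate
19 | C24 methyl compound; C13 ester still α | OC(=O)[C@@]1(C)C=C[C@@H]([C@H](C)C[C@H](C)CCCl)C[C@@H]1C(=O)OC(C)(C)C | intermediate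
20 | trans-diacid (C15 β, C13 α) | OC(=O)[C@@]1(C)C=C[C@@H]([C@H](C)C[C@H](C)CCCl)C[C@@H]1C(=O)O | intermediate
21 | trans-fused anhydride | O=C1OC(=O)[C@@]2(C)C=C[C@@H]([C@H](C)C[C@H](C)CCCl)C[C@H]12 | intermediate
22 | cis-fused anhydride (C13 and C15 both β) | O=C1OC(=O)[C@@]2(C)C=C[C@@H]([C@H](C)C[C@H](C)CCCl)C[C@@H]12 | intermediate
23 | sodium C15 carboxylate of the C13 S-ethyl thioester | CCSC(=O)[C@@H]1C[C@H]([C@H](C)C[C@H](C)CCCl)C=C[C@]1(C)C(=O)[O-].[Na+] | intermediate
24 | C13 S-ethyl thioester, C15 methyl ester (cis) | CCSC(=O)[C@@H]1C[C@H]([C@H](C)C[C@H](C)CCCl)C=C[C@]1(C)C(=O)OC | intermediate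
25 | (R)-methyl hydrogen 3-methylglutarate | C[C@H](CC(=O)O)CC(=O)OC | starting material
26 | 1-tert-butyl 5-methyl (3S)-3-methylpentanedioate | C[C@H](CC(=O)OC(C)(C)C)CC(=O)OC | intermediate
27 | (3S)-5-(tert-butoxy)-3-methyl-5-oxopentanoic acid | C[C@H](CC(=O)OC(C)(C)C)CC(=O)O | intermediate
28 | acrolein | C=CC=O | starting material
29 | aldol adduct, C7/C8 unassigned | C=CC(O)C(C(=O)OC(C)(C)C)[C@@H](C)CC(=O)O | intermediate
30 | C7 acetate of 29 | C=CC(OC(C)=O)C(C(=O)OC(C)(C)C)[C@@H](C)CC(=O)O | intermediate
31 | (3S,4E)-4-(tert-butoxycarbonyl)-3-methylhepta-4,6-dienoic acid | C=C/C=C(/C(=O)OC(C)(C)C)[C@@H](C)CC(=O)O | intermediate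
32 | tert-butyl (2E)-2-[(2R)-1-iodopropan-2-yl]penta-2,4-dienoate | C=C/C=C(/C(=O)OC(C)(C)C)[C@@H](C)CI | intermediate
33 | alkylzinc iodide from 32 | C=C/C=C(/C(=O)OC(C)(C)C)[C@@H](C)C[Zn]I | intermediate
34 | keto chloride | C=C/C=C(/C(=O)OC(C)(C)C)[C@@H](C)CC(=O)[C@@H]1C[C@H]([C@H](C)C[C@H](C)CCCl)C=C[C@]1(C)C(=O)OC | intermediate
35 | keto iodide, precursor of the key step | C=C/C=C(/C(=O)OC(C)(C)C)[C@@H](C)CC(=O)[C@@H]1C[C@H]([C@H](C)C[C@H](C)CCI)C=C[C@]1(C)C(=O)OC | intermediate
36 | 15-membered macrocyclic caesium dienolate | C[C@@H]1CCC/C=C/C(=C([O-])OC(C)(C)C)[C@@H](C)CC(=O)[C@@H]2C[C@@H](C=C[C@]2(C)C(=O)OC)[C@H](C)C1.[Cs+] | intermediate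
37 | caesium C13 alkoxide after the transannular aldol | C[C@@H]1CCC[C@H]2C=C(C(=O)OC(C)(C)C)[C@@H](C)C[C@]2([O-])[C@@H]2C[C@@H](C=C[C@]2(C)C(=O)OC)[C@H](C)C1.[Cs+] | intermediate
38 | tetracyclic spirolactone tert-butyl ester, C18=C19 alkene | C[C@@H]1CCC[C@H]2C=C(C(=O)OC(C)(C)C)[C@@H](C)C[C@@]23OC(=O)[C@@]2(C)C=C[C@H](C[C@H]23)[C@H](C)C1 | intermediate
39 | 18α,19α-diol | C[C@@H]1CCC[C@H]2C=C(C(=O)OC(C)(C)C)[C@@H](C)C[C@@]23OC(=O)[C@@]2(C)[C@H](O)[C@H](O)[C@H](C[C@H]23)[C@H](C)C1 | intermediate
40 | tert-butyl ester of the target | C[C@@H]1CCC[C@H]2C=C(C(=O)OC(C)(C)C)[C@@H](C)C[C@@]23OC(=O)[C@@]2(C)C(=O)C(=O)[C@H](C[C@H]23)[C@H](C)C1 | intermediate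
41 | CNP0115928.1 | C[C@@H]1CCC[C@H]2C=C(C(=O)O)[C@@H](C)C[C@@]23OC(=O)[C@@]2(C)C(=O)C(=O)[C@H](C[C@H]23)[C@H](C)C1 | target

Total step count: 23. Longest linear sequence: 16 steps (1–3, 6–12, 18–23).

Steps most likely to fail

1. Step 20 (Proposed new method).
   * What may go wrong: the C4 radical may capture hydrogen from the medium or undergo a 1,5-hydrogen shift from C23 before the slow macrocyclisation. Intermolecular addition may lead to oligomers. The dienolate may be protonated at C6 to a conjugated enoate that Cs2CO3 cannot re-enolise.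
   * Fallback (known chemistry, two separate operations): it sets out from 35. Slow addition of Bu3SnH/AIBN in refluxing benzene at 1 mM performs the established tin-hydride macrocyclisation onto an acrylate-type acceptor and gives the 15-membered β,γ-unsaturated keto diester F1, together with its conjugated isomer. Treatment with KHMDS in THF (−78 → 0 °C) then regenerates the dienolate stoichiometrically in the absence of proton sources. Transannular vinylogous aldol addition and lactonisation bring the material back to the route at 38.

2. Step 6.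
   * What may go wrong: the β-ester may compete with the formyl group for the endo position, facial shielding may be incomplete, and the strong acid may degrade the dienyl ester.
   * Fallback (separation instead of catalyst control): it sets out from 7 and 11. EtAlCl2 in CH2Cl2 at −78 °C gives the endo adduct 12 together with the adduct of opposite ring configuration F2. Because both carry the same C2 centre they are diastereomers. Pinnick oxidation of the mixture gives 13 and the diastereomeric acid F3. Acid 13 is crystallised as its 1-phenylethylammonium salt F4 (one antipode of the amine, whichever deposits 13 rather than F3) and released with dilute acid, returning to the route at 13.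

3. Step 11.
   * What may go wrong: the sequence may stall at the trans-fused or mixed anhydride, so that C22 is only partly inverted, or prolonged heating with amine may attack the alkyl chloride.
   * Fallback (kinetic protonation instead of strain-driven equilibration): it sets out from 19. TMSCHN2 gives the trans methyl tert-butyl diester F5. LDA (THF, −78 → −30 °C) forms the C22 ester enolate, which is quenched at −78 °C with 2,6-di-tert-butyl-4-methylphenol from the α face, opposite the pseudoaxial C15 ester, to give the cis diester F6. TFA gives the cis C13 acid F7. EtSH, EDC and catalytic DMAP at 0 °C then return to the route at 24.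

Further compounds
F1 | step 20 | 15-membered β,γ-unsaturated keto diester (C8 unassigned) | C[C@@H]1CCC/C=C/C(C(=O)OC(C)(C)C)[C@@H](C)CC(=O)[C@@H]2C[C@@H](C=C[C@]2(C)C(=O)OC)[C@H](C)C1
F2 | step 6 | endo adduct of opposite ring configuration | O=C[C@]1(C)[C@H](OC(=O)CC[C@H](C)CCCl)C=CC[C@H]1C(=O)OC(C)(C)C
F3 | step 6 | C15 acid of F2 | OC(=O)[C@]1(C)[C@H](OC(=O)CC[C@H](C)CCCl)C=CC[C@H]1C(=O)OC(C)(C)C
F4 | step 6 | 1-phenylethylammonium salt of 13 (configuration of the amine not encoded in the SMILES) | [O-]C(=O)[C@@]1(C)[C@@H](OC(=O)CC[C@H](C)CCCl)C=CC[C@@H]1C(=O)OC(C)(C)C.CC([NH3+])c1ccccc1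
F5 | step 11 | trans C15 methyl C13 tert-butyl diester | COC(=O)[C@@]1(C)C=C[C@@H]([C@H](C)C[C@H](C)CCCl)C[C@@H]1C(=O)OC(C)(C)C
F6 | step 11 | cis C15 methyl C13 tert-butyl diester | COC(=O)[C@@]1(C)C=C[C@@H]([C@H](C)C[C@H](C)CCCl)C[C@H]1C(=O)OC(C)(C)C
F7 | step 11 | cis C13 acid C15 methyl ester | COC(=O)[C@@]1(C)C=C[C@@H]([C@H](C)C[C@H](C)CCCl)C[C@H]1C(=O)O
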